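## The problem

CNP0255890.0 (31) is a linear chain of ten oxygenated benzene rings, lettered here A (the 2,4,6-trihydroxyphenyl end) to J (the 3,4,5-trihydroxyphenoxy end). The rings are joined only by nine diaryl ether oxygens. There is no ring fusion, no ring-to-ring carbon bond and no stereocentre, so no stereocontrol is needed and none can be relayed. The task is one of oxygenation pattern and of the order in which the C–O bonds are made.

Between the end rings the same pair occurs four times. Rings B, D, F and H carry oxygen at C1, C3, C4 and C5, are etherified at C1 and C4, and have hydrogen at C2 and C6. Rings C, E, G and I are pentaoxygenated and etherified at the adjacent carbons C1 and C2. Each of the nine ether bonds ends on one carbon whose two neighbours both bear oxygen (C2 of A, C, E, G, I; C4 of B, D, F, H). Every intermolecular coupling therefore joins hindered, electron-rich partners with no activation for uncatalysed substitution.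

The 26 free hydroxyls sit on pyrogallol- and hydroxyquinol-type rings that oxidise readily in base and air. They have to stay masked until the last step and be released under non-oxidising conditions.

The feature that opens the key step is the pattern of ring D (and equally B, F, H). The aryloxy carbon C4 lies between two oxygenated carbons, the fourth oxygen is para at C1, and C2 and C6 are CH. This is the pattern produced when an aryloxyketene carbon is flanked by a ketene carbonyl and an alkoxyalkyne carbon, and a second ynol ether supplies C1 and C2.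

## Retrosynthesis

**31 ⇒ 30.** The 26 O–H bonds are traced back to 22 methyl and 4 ethyl ethers in the per-O-alkylated decamer 30. Simple alkyl ethers are the only masks that pass through ketene chemistry, thermolysis, fluoride, hydrogenolysis and basic copper couplings. Benzyl is kept free as the one temporary group. The forward step must cleave all 26 ethers without touching the nine diaryl ethers and without oxidising the product.

**30 ⇒ 28 + 29.** The bond between the bridging oxygen and C2 of ring A is cut. Ring A can be bought with the halogen in place as 2-iodo-1,3,5-trimethoxybenzene 29, so building it would gain nothing. Placing this coupling last lets the small hindered partner 29 be used in excess against the valuable nonamer phenol 28.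

**28 ⇒ 1 + four units of 20.** The O–C2 bonds of rings C, E, G and I are cut in turn: 27 ⇒ 26 + 20, 25 ⇒ 24 + 20, 23 ⇒ 22 + 20, 21 ⇒ 1 + 20. The four inner pairs are identical, so one building block serves for all of them. This is dimer 20, with iodine at C2 of its pentaoxygenated ring and a benzyl ether at C1 of its other ring. Ring J is the commercial phenol 1.

A three-fragment union around a central D–E unit was weighed against this. It needs a D–E piece with a free phenol and a hindered halide in the same molecule to couple selectively with a second, equally hindered halide. Growth from ring J removes that question: the halide partner 20 never carries a free phenol, and the chain end is unmasked by hydrogenolysis (21 → 22, 23 → 24, 25 → 26, 27 → 28) only after its own iodine has been used. The price is linearity. Each coupling needs an unhindered, electron-rich phenol to displace a di-ortho-oxygenated aryl iodide.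

**20 ⇒ 18 ⇒ 17.** No skeletal bond is cut. The benzyl ether of 20 replaces the silyl ether of 18 because a silyl aryl ether could migrate to the phenoxide partner under the coupling conditions. 18 is the methyl ether of phenol 17. Methyl is chosen over a second ethyl to keep the final dealkylation easy.

**17 ⇒ 8 + 12 (key disconnection).** In the tetraoxygenated ring the C2–C3 and C6–C1 bonds are cut. C3 is the carbonyl carbon of cyclobutenone 8, C4 its aryloxy carbon, C5 its ethoxy carbon and C6 its CH. C1 and C2 are the two carbons of (triisopropylsilyloxy)acetylene 12. This cut has three advantages over cuts that start from a ready-made aromatic ring: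

- The hindered C4–O bond is not made by coupling at all. It is the ether oxygen of the ketene precursor.
- The three ring oxygens emerge differentiated as free OH, OEt and OSi.
- The only aromatic starting material needed is phenol 1.

Iodine is carried at C2 of the aryloxy ring in preference to bromine. It is inert in steps 2 to 7 and is the better leaving group for the later couplings. The forward reaction must trap a transient vinylketene with the alkyne in one regiochemical sense.

**8 ⇒ 4 + 5; 4 ⇒ 2 + 3; 2 ⇒ 1.** The cyclobutenone is opened across its C1–C2 and C3–C4 bonds to aryloxyketene 7 and ethoxyacetylene 5. The ketene comes from acid chloride 6 of aryloxyacetic acid 4, made from iodophenol 2 and bromoacetic acid 3. 2 is the mono-iodination product of 1. Each step is a standard operation on a small molecule.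

**12 ⇒ 9.** The O–Si and C–O bonds of the ynol ether are cut back through lithium ethynolate 11 and lithium acetylide 10 to acetylene 9.

## Roads not taken

**Alternative 1:** Both ether bonds of ring G are cut, and the ring is introduced as the [(C5H5)Ru]+ hexafluorophosphate complex of 1,2-dichloro-3,4,5-trimethoxybenzene, A1. In the forward step two phenoxides replace the two chlorides one after the other in one flask, giving the ruthenium-bound pentamer F–J, A2.

- Merits: substitution on such cationic arene complexes runs near room temperature and accepts a 2,6-dialkoxyphenoxide, the nucleophile copper catalysis handles least well. Two hindered ether bonds form in one operation. In the C–O bond-forming event itself this road is better than the chosen one.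
- Weak points: the two chlorides of A1 differ only by their neighbours (H versus OMe). The first, bulky phenoxide must choose C1 cleanly, or regioisomeric pentamers result that would be very hard to separate. Three methoxy donors lower the electrophilicity of the complex. One stoichiometric ruthenium, one complexation and one photochemical decomplexation are spent per pentaoxygenated ring, and there are four such rings.
- Comparison: the chosen plan offers copper in catalytic amount, a halogen position fixed beyond doubt by phenol 1, and one building block used four times.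

**Alternative 2:** A C–C bond of ring A is cut, in the manner of polyketide biosynthesis. Dimethyl 4-[4-(benzyloxy)-3,5-dimethoxyphenoxy]-3,5-dioxoheptanedioate A3 would undergo base-mediated intramolecular Claisen condensation to the phloroglucinol ester A4, which carries rings A and B.

- Merits: mild base, free hydroxyls directly, and the hindered ether at C2 of ring A in place before the ring exists. It avoids the hardest coupling of the chosen route (step 16) and is better in that respect.
- Weak points: A3 is a sensitive tetracarbonyl compound with no short preparation. Lactonisation to a pyrone and aldol closure compete with the Claisen mode. The extra ester has to be removed and the three new hydroxyls protected again before eight further couplings.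
- Comparison: the effort goes into the one ring that is commercial as 29, and one ring of ten is built. The chosen annulation supplies a ring type needed four times and hard to buy with its oxygens differentiated.

**Alternative 3:** The C1–C2 bond of pentaoxygenated ring C is cut. A squarate-derived 4-methoxy-4-[(Z)-2-aryloxyvinyl]cyclobutenone A5, carrying rings A and B on the vinyl ether oxygen, would open on heating to a dienylketene and close by 6π electrocyclisation to the trimer phenol A6, with a free hydroxyl at C2 of ring C.

- Merits: the ring closure is unimolecular, whereas the chosen step 5 must trap a ketene bimolecularly. The substitution pattern is fixed by the squarate. The free hydroxyl appears where the next ether is needed, as a hindered phenol that would meet an unhindered halide, the polarity copper catalysis handles best. In certainty of the ring-forming event this road is the stronger one.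
- Weak points: A5 needs a (Z)-2-aryloxyvinyl organometallic, a species prone to lose aryloxide by β-elimination, and O-methylation of a tertiary alkoxide. The ring it builds has the substitution of phenol 1, which one iodination turns into the needed electrophile. Repeating the sequence for rings E, G and I would put four thermolyses on ever larger fragments.
- Comparison: the chosen plan builds the ring type that is not commercially available in differentiated form, and it forms the hindered C4–O bond by a simple alkylation.

Key step: step 5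

Assumption: rotation about the diaryl ether bonds is taken as free, so that 31 and its precursors are single achiral compounds without atropisomers to control.

## Route

Step 1
Reactants: 1 3,4,5-trimethoxyphenol
Product: 2 2-iodo-3,4,5-trimethoxyphenol
Conditions: NIS (1.0 equiv), CH2Cl2, −20→0 °C, dark
Reagents that add atoms: N-iodosuccinimide, O=C1CCC(=O)N1I
Why: Electrophilic aromatic iodination; the two open positions are equivalent and strongly activated, and one equivalent of reagent at low temperature should hold the reaction at the mono-iodide.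

Step 2
Reactants: 2 2-iodo-3,4,5-trimethoxyphenol; 3 bromoacetic acid
Product: 4 (2-iodo-3,4,5-trimethoxyphenoxy)acetic acid
Conditions: NaOH, H2O, 90 °C; then HCl (aq)
Reagents that add atoms: none
Why: Williamson ether synthesis of an aryloxyacetic acid from the phenoxide and bromoacetate; the aryl iodide is inert to aqueous hydroxide. This unhindered alkylation creates the oxygen that later bridges the two rings of the building block.

Step 3
Reactants: 4 (2-iodo-3,4,5-trimethoxyphenoxy)acetic acid; 5 ethoxyacetylene
Product: 8 racemic 3-ethoxy-4-(2-iodo-3,4,5-trimethoxyphenoxy)cyclobut-2-en-1-one, via acid chloride 6 (not isolated), via aryloxyketene 7 (not isolated)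
Conditions: (COCl)2, cat. DMF, CH2Cl2, 0→23 °C, evaporate; then 5 (3 equiv), Et3N (slow addition), CH2Cl2, 0→23 °C
Reagents that add atoms: none
Why: Dehydrochlorination of the acid chloride gives the aryloxyketene, which enters the known ketene–alkoxyacetylene (2+2) cycloaddition; the nucleophilic CH carbon of the ynol ether bonds to the ketene carbonyl carbon, which places OEt at C3 and OAr at C4. C4 forms as a racemate, which is of no consequence because it becomes an aromatic carbon in step 5.

Step 4
Reactants: 9 acetylene
Product: 12 (triisopropylsilyloxy)acetylene, via lithium acetylide 10 (not isolated), via lithium ethynolate 11 (not isolated)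
Conditions: n-BuLi, THF, −78 °C; LiOOt-Bu [from t-BuOOH, LiN(SiMe3)2], −78→−20 °C; TIPSOTf, −78→0 °C
Reagents that add atoms: tert-butyl hydroperoxide, CC(C)(C)OO; triisopropylsilyl trifluoromethanesulfonate, CC(C)[Si](C(C)C)(C(C)C)OS(=O)(=O)C(F)(F)F
Why: Peroxide oxidation of a lithium acetylide to the ynolate followed by O-silylation is the established route from terminal alkynes to triisopropylsilyl ynol ethers, applied here to the parent acetylide. The bulky silyl group favours O- over C-silylation and slows the 1,3-shift to a silylketene.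

Step 5
Reactants: 8 racemic 3-ethoxy-4-(2-iodo-3,4,5-trimethoxyphenoxy)cyclobut-2-en-1-one; 12 (triisopropylsilyloxy)acetylene
Product: 17 3-ethoxy-2-(2-iodo-3,4,5-trimethoxyphenoxy)-5-(triisopropylsilyloxy)phenol, via vinylketene 13 (not isolated), via vinylcyclobutenone 14 (not isolated), via dienylketene 15 (not isolated), via cyclohexadienone 16 (not isolated)
Conditions: 12 (2 equiv), toluene (0.1 M), 80 °C, then 110 °C, argon, dark
Reagents that add atoms: none
Why: Danheiser benzannulation of a cyclobutenone with a siloxyalkyne, applied here to a 3-alkoxy-4-aryloxy substrate. Heating opens 8 by 4π electrocyclic cleavage of its C1–C4 bond, the donor aryloxy group turning outward as 4-oxygen substituents of squarate-derived cyclobutenones do, to give vinylketene 13. The ketene C=C bond of 13 then adds 12 in a (2+2) cycloaddition in which the unsubstituted alkyne carbon bonds to the ketene carbonyl carbon and the silyloxy carbon to the ketene CH, giving 14 and the two new C–C bonds. 14 opens reversibly to dienylketene 15, and only the isomer with the alkenyl group turned inward can go on. The ring closes by thermal disrotatory 6π electrocyclisation between the ketene carbon and the aryloxy-bearing terminus (six-membered carbocycle 16), and enolisation gives phenol 17. No stereocentre survives, since C4 of 8 and C6 of 16 both end as aromatic carbons. The selectivity needed is the orientation of the (2+2) step, which puts the silyloxy carbon para and the new hydroxyl ortho to the aryloxy carbon; it follows from the match between the nucleophilic CH terminus of the polarised ynol ether and the electrophilic ketene carbon. Excess 12 and moderate dilution are meant to make trapping of 13 faster than ketene dimerisation or acylation of 17.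

Step 6
Reactants: 17 3-ethoxy-2-(2-iodo-3,4,5-trimethoxyphenoxy)-5-(triisopropylsilyloxy)phenol
Product: 18 [3-ethoxy-4-(2-iodo-3,4,5-trimethoxyphenoxy)-5-methoxyphenoxy]triisopropylsilane
Conditions: MeI, K2CO3, acetone, 50 °C
Reagents that add atoms: iodomethane, CI
Why: Williamson O-methylation of the only free phenol; a triisopropylsilyl aryl ether is stable to K2CO3 in acetone.

Step 7
Reactants: 18 [3-ethoxy-4-(2-iodo-3,4,5-trimethoxyphenoxy)-5-methoxyphenoxy]triisopropylsilane
Product: 20 5-(benzyloxy)-1-ethoxy-2-(2-iodo-3,4,5-trimethoxyphenoxy)-3-methoxybenzene, via cesium phenoxide 19 (not isolated)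
Conditions: CsF, BnBr, DMF, 23 °C
Reagents that add atoms: benzyl bromide, BrCc1ccccc1
Why: One-flask fluoride desilylation and benzylation of an aryl silyl ether; the phenoxide is alkylated as it forms, so no compound with both a free phenol and an aryl iodide is handled.

Step 8
Reactants: 1 3,4,5-trimethoxyphenol; 20 5-(benzyloxy)-1-ethoxy-2-(2-iodo-3,4,5-trimethoxyphenoxy)-3-methoxybenzene
Product: 21 trimer H–I–J benzyl ether, 5-(benzyloxy)-1-ethoxy-3-methoxy-2-[3,4,5-trimethoxy-2-(3,4,5-trimethoxyphenoxy)phenoxy]benzene
Conditions: CuI (10 mol%), picolinic acid (20 mol%), K3PO4, DMSO, 90 °C, argon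
Reagents that add atoms: none
Why: Ullmann-type diaryl ether synthesis under conditions developed for hindered partners; an unhindered electron-rich phenoxide displaces iodide from the di-ortho-oxygenated ring. The iodide partner has no free hydroxyl, so self-condensation is excluded.

Step 9
Reactants: 21 trimer H–I–J benzyl ether
Product: 22 trimer H–I–J phenol, 3-ethoxy-5-methoxy-4-[3,4,5-trimethoxy-2-(3,4,5-trimethoxyphenoxy)phenoxy]phenol
Conditions: H2 (1 atm), 10% Pd/C, EtOAc–MeOH, 23 °C
Reagents that add atoms: none
Why: Hydrogenolysis of the benzyl aryl ether; methyl, ethyl and diaryl ethers are inert and no carbon–halogen bond remains in the molecule.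

Step 10
Reactants: 22 trimer H–I–J phenol; 20 5-(benzyloxy)-1-ethoxy-2-(2-iodo-3,4,5-trimethoxyphenoxy)-3-methoxybenzene
Product: 23 pentamer F–J benzyl ether (20 with its iodine replaced by the aryloxy residue of 22)
Conditions: CuI (10 mol%), picolinic acid (20 mol%), K3PO4, DMSO, 90 °C, argon
Reagents that add atoms: none
Why: The same Ullmann-type coupling as step 8; the reacting phenol has the same local environment (OEt and OMe meta, aryloxy para) at every chain length.

Step 11
Reactants: 23 pentamer F–J benzyl ether
Product: 24 pentamer F–J phenol (free hydroxyl at C1 of ring F)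
Conditions: H2 (1 atm), 10% Pd/C, EtOAc–MeOH, 23 °C
Reagents that add atoms: none
Why: Benzyl ether hydrogenolysis as in step 9.

Step 12
Reactants: 24 pentamer F–J phenol; 20 5-(benzyloxy)-1-ethoxy-2-(2-iodo-3,4,5-trimethoxyphenoxy)-3-methoxybenzene
Product: 25 heptamer D–J benzyl ether (20 with its iodine replaced by the aryloxy residue of 24)
Conditions: CuI (10 mol%), picolinic acid (20 mol%), K3PO4, DMSO, 90 °C, argon
Reagents that add atoms: none
Why: Ullmann-type coupling as in step 8; this use of 20 supplies rings D and E.

Step 13
Reactants: 25 heptamer D–J benzyl ether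
Product: 26 heptamer D–J phenol (free hydroxyl at C1 of ring D)
Conditions: H2 (1 atm), 10% Pd/C, EtOAc–MeOH, 23 °C
Reagents that add atoms: none
Why: Benzyl ether hydrogenolysis as in step 9.

Step 14
Reactants: 26 heptamer D–J phenol; 20 5-(benzyloxy)-1-ethoxy-2-(2-iodo-3,4,5-trimethoxyphenoxy)-3-methoxybenzene
Product: 27 nonamer B–J benzyl ether (20 with its iodine replaced by the aryloxy residue of 26)
Conditions: CuI (10 mol%), picolinic acid (20 mol%), K3PO4, DMSO, 90 °C, argon
Reagents that add atoms: none
Why: Ullmann-type coupling as in step 8.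

Step 15
Reactants: 27 nonamer B–J benzyl ether
Product: 28 nonamer B–J phenol (free hydroxyl at C1 of ring B)
Conditions: H2 (1 atm), 10% Pd/C, EtOAc–MeOH, 23 °C
Reagents that add atoms: none
Why: Benzyl ether hydrogenolysis as in step 9.

Step 16
Reactants: 28 nonamer B–J phenol; 29 2-iodo-1,3,5-trimethoxybenzene
Product: 30 per-O-alkylated decamer A–J (28 arylated on its free oxygen by the 2,4,6-trimethoxyphenyl group)
Conditions: 29 (3 equiv), CuI (20 mol%), picolinic acid (40 mol%), K3PO4, DMSO, 100 °C, argon
Reagents that add atoms: none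
Why: Ullmann-type coupling of the unhindered chain phenol with a 2,6-dimethoxyaryl iodide; the cheap hindered partner is used in excess.

Step 17
Reactants: 30 per-O-alkylated decamer A–J
Product: 31 CNP0255890.0
Conditions: BBr3 (excess), CH2Cl2, −78→23 °C; then degassed H2O, 0 °C, argon
Reagents that add atoms: none
Why: Lewis-acid cleavage of aryl methyl and ethyl ethers with BBr3; diaryl ether bonds are not cleaved. Work-up and isolation under argon keep the pyrogallol-type rings from oxidising.

## Compound list

1 | 3,4,5-trimethoxyphenol | COc1cc(O)cc(OC)c1OC | starting material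
2 | 2-iodo-3,4,5-trimethoxyphenol | COc1cc(O)c(I)c(OC)c1OC | intermediate
3 | bromoacetic acid | OC(=O)CBr | starting material
4 | (2-iodo-3,4,5-trimethoxyphenoxy)acetic acid | COc1cc(OCC(=O)O)c(I)c(OC)c1OC | intermediate
5 | ethoxyacetylene | CCOC#C | starting material
6 | (2-iodo-3,4,5-trimethoxyphenoxy)acetyl chloride | COc1cc(OCC(=O)Cl)c(I)c(OC)c1OC | intermediate
7 | (2-iodo-3,4,5-trimethoxyphenoxy)ketene | COc1cc(OC=C=O)c(I)c(OC)c1OC | intermediate
8 | racemic 3-ethoxy-4-(2-iodo-3,4,5-trimethoxyphenoxy)cyclobut-2-en-1-one | CCOC1=CC(=O)C1Oc1cc(OC)c(OC)c(OC)c1I | intermediate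
9 | acetylene | C#C | starting material
10 | lithium acetylide | [Li+].[C-]#C | intermediate
11 | lithium ethynolate | [Li+].[O-]C#C | intermediate
12 | (triisopropylsilyloxy)acetylene | C#CO[Si](C(C)C)(C(C)C)C(C)C | intermediate
13 | (3Z)-3-ethoxy-4-(2-iodo-3,4,5-trimethoxyphenoxy)buta-1,3-dien-1-one | O=C=C/C(OCC)=C/Oc1cc(OC)c(OC)c(OC)c1I | intermediate
14 | racemic 4-[(Z)-1-ethoxy-2-(2-iodo-3,4,5-trimethoxyphenoxy)ethenyl]-3-(triisopropylsilyloxy)cyclobut-2-en-1-one | O=C1C=C(O[Si](C(C)C)(C(C)C)C(C)C)C1/C(OCC)=C/Oc1cc(OC)c(OC)c(OC)c1I | intermediate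
15 | (3E,5Z)-5-ethoxy-6-(2-iodo-3,4,5-trimethoxyphenoxy)-3-(triisopropylsilyloxy)hexa-1,3,5-trien-1-one | O=C=C/C(O[Si](C(C)C)(C(C)C)C(C)C)=C\C(OCC)=C\Oc1cc(OC)c(OC)c(OC)c1I | intermediate
16 | racemic 5-ethoxy-6-(2-iodo-3,4,5-trimethoxyphenoxy)-3-(triisopropylsilyloxy)cyclohexa-2,4-dien-1-one | O=C1C=C(O[Si](C(C)C)(C(C)C)C(C)C)C=C(OCC)C1Oc1cc(OC)c(OC)c(OC)c1I | intermediate
17 | 3-ethoxy-2-(2-iodo-3,4,5-trimethoxyphenoxy)-5-(triisopropylsilyloxy)phenol | CCOc1cc(O[Si](C(C)C)(C(C)C)C(C)C)cc(O)c1Oc1cc(OC)c(OC)c(OC)c1I | intermediate
18 | [3-ethoxy-4-(2-iodo-3,4,5-trimethoxyphenoxy)-5-methoxyphenoxy]triisopropylsilane | CCOc1cc(O[Si](C(C)C)(C(C)C)C(C)C)cc(OC)c1Oc1cc(OC)c(OC)c(OC)c1I | intermediate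
19 | cesium 3-ethoxy-4-(2-iodo-3,4,5-trimethoxyphenoxy)-5-methoxyphenoxide | [Cs+].[O-]c1cc(OCC)c(Oc2cc(OC)c(OC)c(OC)c2I)c(OC)c1 | intermediate
20 | 5-(benzyloxy)-1-ethoxy-2-(2-iodo-3,4,5-trimethoxyphenoxy)-3-methoxybenzene | CCOc1cc(OCc2ccccc2)cc(OC)c1Oc1cc(OC)c(OC)c(OC)c1I | intermediate
21 | trimer H–I–J benzyl ether, 5-(benzyloxy)-1-ethoxy-3-methoxy-2-[3,4,5-trimethoxy-2-(3,4,5-trimethoxyphenoxy)phenoxy]benzene | CCOc1cc(OCc2ccccc2)cc(OC)c1Oc1cc(OC)c(OC)c(OC)c1Oc1cc(OC)c(OC)c(OC)c1 | intermediate
22 | trimer H–I–J phenol, 3-ethoxy-5-methoxy-4-[3,4,5-trimethoxy-2-(3,4,5-trimethoxyphenoxy)phenoxy]phenol | CCOc1cc(O)cc(OC)c1Oc1cc(OC)c(OC)c(OC)c1Oc1cc(OC)c(OC)c(OC)c1 | intermediate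
23 | pentamer F–J benzyl ether | c1ccccc1COc1cc(OCC)c(Oc2cc(OC)c(OC)c(OC)c2Oc2cc(OCC)c(Oc3cc(OC)c(OC)c(OC)c3Oc3cc(OC)c(OC)c(OC)c3)c(OC)c2)c(OC)c1 | intermediate
24 | pentamer F–J phenol | Oc1cc(OCC)c(Oc2cc(OC)c(OC)c(OC)c2Oc2cc(OCC)c(Oc3cc(OC)c(OC)c(OC)c3Oc3cc(OC)c(OC)c(OC)c3)c(OC)c2)c(OC)c1 | intermediate
25 | heptamer D–J benzyl ether | c1ccccc1COc1cc(OCC)c(Oc2cc(OC)c(OC)c(OC)c2Oc2cc(OCC)c(Oc3cc(OC)c(OC)c(OC)c3Oc3cc(OCC)c(Oc4cc(OC)c(OC)c(OC)c4Oc4cc(OC)c(OC)c(OC)c4)c(OC)c3)c(OC)c2)c(OC)c1 | intermediate
26 | heptamer D–J phenol | Oc1cc(OCC)c(Oc2cc(OC)c(OC)c(OC)c2Oc2cc(OCC)c(Oc3cc(OC)c(OC)c(OC)c3Oc3cc(OCC)c(Oc4cc(OC)c(OC)c(OC)c4Oc4cc(OC)c(OC)c(OC)c4)c(OC)c3)c(OC)c2)c(OC)c1 | intermediate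
27 | nonamer B–J benzyl ether | c1ccccc1COc1cc(OCC)c(Oc2cc(OC)c(OC)c(OC)c2Oc2cc(OCC)c(Oc3cc(OC)c(OC)c(OC)c3Oc3cc(OCC)c(Oc4cc(OC)c(OC)c(OC)c4Oc4cc(OCC)c(Oc5cc(OC)c(OC)c(OC)c5Oc5cc(OC)c(OC)c(OC)c5)c(OC)c4)c(OC)c3)c(OC)c2)c(OC)c1 | intermediate
28 | nonamer B–J phenol | Oc1cc(OCC)c(Oc2cc(OC)c(OC)c(OC)c2Oc2cc(OCC)c(Oc3cc(OC)c(OC)c(OC)c3Oc3cc(OCC)c(Oc4cc(OC)c(OC)c(OC)c4Oc4cc(OCC)c(Oc5cc(OC)c(OC)c(OC)c5Oc5cc(OC)c(OC)c(OC)c5)c(OC)c4)c(OC)c3)c(OC)c2)c(OC)c1 | intermediate
29 | 2-iodo-1,3,5-trimethoxybenzene | COc1cc(OC)c(I)c(OC)c1 | starting material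
30 | per-O-alkylated decamer A–J (22 OMe, 4 OEt) | COc1cc(OC)cc(OC)c1Oc1cc(OCC)c(Oc2cc(OC)c(OC)c(OC)c2Oc2cc(OCC)c(Oc3cc(OC)c(OC)c(OC)c3Oc3cc(OCC)c(Oc4cc(OC)c(OC)c(OC)c4Oc4cc(OCC)c(Oc5cc(OC)c(OC)c(OC)c5Oc5cc(OC)c(OC)c(OC)c5)c(OC)c4)c(OC)c3)c(OC)c2)c(OC)c1 | intermediate
31 | CNP0255890.0 | Oc1cc(O)c(Oc2cc(O)c(Oc3cc(O)c(O)c(O)c3Oc3cc(O)c(Oc4cc(O)c(O)c(O)c4Oc4cc(O)c(Oc5cc(O)c(O)c(O)c5Oc5cc(O)c(Oc6cc(O)c(O)c(O)c6Oc6cc(O)c(O)c(O)c6)c(O)c5)c(O)c4)c(O)c3)c(O)c2)c(O)c1 | target

## Step count and least certain steps

Total: 17 steps. Longest linear sequence: 16 steps (steps 1–3 and 5–17; step 4 is a one-step side branch). Building block 20 is consumed four times, so steps 1–7 have to be run on the largest scale.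

**Step 5 (key step).** The bimolecular trapping of vinylketene 13 by 12 may lose against self-condensation of the ketene or against acylation of the product phenol by 13. The vinylogous-ester cyclobutenone may also need temperatures at which the silyl group of 12 migrates from oxygen to carbon, and the cascade may stall before the last ring opening.

Fallback, from 2 to 17: the vinylketene would be made at low temperature from an open-chain acid chloride instead of from the four-membered ring.

- Phenol 2 would be alkylated (K2CO3, acetone) with ethyl (2E)-4-bromo-3-ethoxybut-2-enoate F1 to give ethyl (2E)-3-ethoxy-4-(2-iodo-3,4,5-trimethoxyphenoxy)but-2-enoate F2.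
- Saponification (LiOH, THF–H2O) would give (2E)-3-ethoxy-4-(2-iodo-3,4,5-trimethoxyphenoxy)but-2-enoic acid F3, and (COCl)2 would give (2E)-3-ethoxy-4-(2-iodo-3,4,5-trimethoxyphenoxy)but-2-enoyl chloride F4.
- 1,4-Dehydrochlorination of F4 with Et3N in the presence of a large excess of 12 at 0–23 °C should generate 13 where 12 is stable. Warming would complete the passage through 14, 15 and 16 to 17.

The detour bypasses 8 and would also serve if step 3 failed.

**Step 4.** Monolithium acetylide may disproportionate on warming before it is oxidised. The parent ynolate may be protonated or silylated on carbon. The volatile, acid-sensitive product may be lost on isolation.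

Fallback, from 5 to 12: the terminal carbon would be blocked by silicon.

- Deprotonation of 5 (n-BuLi) and quenching with chlorotrimethylsilane would give 1-ethoxy-2-(trimethylsilyl)acetylene F5.
- Thermal retro-ene loss of ethylene at about 120 °C would give (trimethylsilyl)ketene F6.
- Deprotonation at −100 °C (n-BuLi) would give lithium 2-(trimethylsilyl)ethynolate F7, and O-silylation with TIPSOTf would give 1-(triisopropylsilyloxy)-2-(trimethylsilyl)acetylene F8.
- Selective cleavage of the alkynyl C–Si bond (K2CO3, MeOH, 0 °C) would return to 12.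

**Step 8 (and its repeats, steps 10, 12, 14 and 16).** Copper insertion into the di-ortho-oxygenated, electron-rich C–I bond may be slow. Reductive loss of iodine and oxidative degradation of the electron-rich phenoxide would then compete with ether formation.

Fallback, from 20 to 21: the roles of the partners would be reversed, so that the hindered ring becomes the phenol and the halide is unhindered.

- Iodine–magnesium exchange on 20 (i-PrMgCl·LiCl, THF, −20 °C) and quenching with B(OMe)3 would give, after hydrolysis, {2-[4-(benzyloxy)-2-ethoxy-6-methoxyphenoxy]-4,5,6-trimethoxyphenyl}boronic acid F9.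
- Oxidation (H2O2, NaOH) would give 6-[4-(benzyloxy)-2-ethoxy-6-methoxyphenoxy]-2,3,4-trimethoxyphenol F10.
- F10 would be coupled with commercial 5-bromo-1,2,3-trimethoxybenzene F11 under the same CuI/picolinic acid conditions to give 21.

For the later rounds the same reversal would require the chain phenol as an aryl sulfonate under palladium catalysis. It is not elaborated here.

**Step 17.** Dealkylation at 26 sites may stop short, the ethyl ethers being the slowest, and leave mixtures of partly alkylated material. The liberated pyrogallol-type rings may oxidise during isolation.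

Fallback, from 30 to 31: the polyphenol would be captured in a stable, purifiable form.

- Dealkylation with AlCl3 and ethanethiol in CH2Cl2 (hard acid, soft nucleophile) would be followed in the same flask by acetylation (Ac2O, pyridine) to the hexacosa-O-acetate of 31, F12.
- F12 would be purified by chromatography on silica.
- Acid methanolysis (HCl in MeOH, 23 °C, argon) would release 31.

## Further compounds

F1 | step 5 | ethyl (2E)-4-bromo-3-ethoxybut-2-enoate | CCOC(=O)/C=C(/OCC)CBr
F2 | step 5 | ethyl (2E)-3-ethoxy-4-(2-iodo-3,4,5-trimethoxyphenoxy)but-2-enoate | CCOC(=O)/C=C(/OCC)COc1cc(OC)c(OC)c(OC)c1I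
F3 | step 5 | (2E)-3-ethoxy-4-(2-iodo-3,4,5-trimethoxyphenoxy)but-2-enoic acid | OC(=O)/C=C(/OCC)COc1cc(OC)c(OC)c(OC)c1I
F4 | step 5 | (2E)-3-ethoxy-4-(2-iodo-3,4,5-trimethoxyphenoxy)but-2-enoyl chloride | ClC(=O)/C=C(/OCC)COc1cc(OC)c(OC)c(OC)c1I
F5 | step 4 | 1-ethoxy-2-(trimethylsilyl)acetylene | CCOC#C[Si](C)(C)C
F6 | step 4 | (trimethylsilyl)ketene | C[Si](C)(C)C=C=O
F7 | step 4 | lithium 2-(trimethylsilyl)ethynolate | [Li+].[O-]C#C[Si](C)(C)C
F8 | step 4 | 1-(triisopropylsilyloxy)-2-(trimethylsilyl)acetylene | C[Si](C)(C)C#CO[Si](C(C)C)(C(C)C)C(C)C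
F9 | step 8 | {2-[4-(benzyloxy)-2-ethoxy-6-methoxyphenoxy]-4,5,6-trimethoxyphenyl}boronic acid | CCOc1cc(OCc2ccccc2)cc(OC)c1Oc1cc(OC)c(OC)c(OC)c1B(O)O
F10 | step 8 | 6-[4-(benzyloxy)-2-ethoxy-6-methoxyphenoxy]-2,3,4-trimethoxyphenol | CCOc1cc(OCc2ccccc2)cc(OC)c1Oc1cc(OC)c(OC)c(OC)c1O
F11 | step 8 | 5-bromo-1,2,3-trimethoxybenzene | COc1cc(Br)cc(OC)c1OC
F12 | step 17 | hexacosa-O-acetate of 31 | CC(=O)Oc1cc(OC(C)=O)c(Oc2cc(OC(C)=O)c(Oc3cc(OC(C)=O)c(OC(C)=O)c(OC(C)=O)c3Oc3cc(OC(C)=O)c(Oc4cc(OC(C)=O)c(OC(C)=O)c(OC(C)=O)c4Oc4cc(OC(C)=O)c(Oc5cc(OC(C)=O)c(OC(C)=O)c(OC(C)=O)c5Oc5cc(OC(C)=O)c(Oc6cc(OC(C)=O)c(OC(C)=O)c(OC(C)=O)c6Oc6cc(OC(C)=O)c(OC(C)=O)c(OC(C)=O)c6)c(OC(C)=O)c5)c(OC(C)=O)c4)c(OC(C)=O)c3)c(OC(C)=O)c2)c(OC(C)=O)c1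
A1 | alternative 1 | (cyclopentadienyl)(1,2-dichloro-3,4,5-trimethoxybenzene)ruthenium hexafluorophosphate | COc1cc(Cl)c(Cl)c(OC)c1OC.[Ru+2].c1cc[cH-]c1.F[P-](F)(F)(F)(F)F
A2 | alternative 1 | [(C5H5)Ru]PF6 complex of pentamer F–J with the ring F para oxygen benzylated | COc1cc(OCc2ccccc2)cc(OC)c1Oc3cc(OC)c(OC)c(OC)c3Oc4cc(OC)c(Oc5cc(OC)c(OC)c(OC)c5Oc6cc(OC)c(OC)c(OC)c6)c(OC)c4.[Ru+2].c1cc[cH-]c1.F[P-](F)(F)(F)(F)F
A3 | alternative 2 | dimethyl 4-[4-(benzyloxy)-3,5-dimethoxyphenoxy]-3,5-dioxoheptanedioate | COC(=O)CC(=O)C(Oc1cc(OC)c(OCc2ccccc2)c(OC)c1)C(=O)CC(=O)OC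
A4 | alternative 2 | methyl 3-[4-(benzyloxy)-3,5-dimethoxyphenoxy]-2,4,6-trihydroxybenzoate | COC(=O)c1c(O)cc(O)c(Oc2cc(OC)c(OCc3ccccc3)c(OC)c2)c1O
A5 | alternative 3 | racemic 4-[(Z)-2-{2,6-dimethoxy-4-(2,4,6-trimethoxyphenoxy)phenoxy}ethenyl]-2,3,4-trimethoxycyclobut-2-en-1-one | COC1=C(OC)C(OC)(/C=C\Oc2c(OC)cc(Oc3c(OC)cc(OC)cc3OC)cc2OC)C1=O
A6 | alternative 3 | trimer phenol A–B–C, 6-[2,6-dimethoxy-4-(2,4,6-trimethoxyphenoxy)phenoxy]-2,3,4-trimethoxyphenol | Oc1c(OC)c(OC)c(OC)cc1Oc2c(OC)cc(Oc3c(OC)cc(OC)cc3OC)cc2OC
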